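**Retrosynthetic overview**

1. Core numbering used here is that of spiro[4.5]decane: cyclopentane C1 (CHOH), C2 (CH bearing the triene), C3, C4; spiro C5; cyclohexane C6 (C(CH3)OH), C7, C8, C9 (=C(CH3)CHO), C10 (CH bearing (CH2)3OH). Late disconnections: the triene at C2 (Hiyama–Denmark coupling of an oxasilolane with a dienyl iodide), the C2–C bond (silicon-tethered radical cyclization from O1), the enal (oxidation) and the C1 carbinol (enone reduction).
2. Key disconnection: C4–C5 together with C9–C10. One gold-catalysed enyne cyclization / ring-expanding 1,2-shift / iodination converts an acyclic 1-alkenylcyclobutanol enyne, held in a temporary 1,3-dioxa-2-silinane, into the complete spiro[4.5]decanone.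
3. Enabling feature: spiro C5 is quaternary and sits between two oxygen-bearing carbons (C1, a carbinol that can be a ketone, and C6, the tertiary carbinol) and C10, which is bonded to the alkylidene carbon C9. C5–C1(=O) with C4 on C5 is the retron of a cyclobutanol 1,2-shift onto a cation at C5, and C10–C9(=C) is the retron of the alkene-to-alkyne addition that creates that cation.
4. Precursor: Sharpless epoxidation sets C6 (the only stereocenter carried into the key step); epoxy chloride to propargylic alcohol, hydroxyl-directed trans-hydrostannation and addition to cyclobutanone give the Z-alkenylcyclobutanol.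
5. Ring order: cyclobutane (purchased) → dioxasilinane (temporary) → cyclohexane and cyclopentanone together (key step) → oxasilolane (temporary, opened in the last step).

Key step: step 10

Remark: hexa-1,5-diyne (pentane solution) and (3-bromopropoxy)(tert-butyl)diphenylsilane are taken as catalogue compounds, and L-(+)-diethyl tartrate is taken to give the (2S,3S)-epoxide of the E-allylic alcohol, as with other E-3-methylalk-2-en-1-ols.

**Route**

Step 1
Reactants: 1 hexa-1,5-diyne
Product: 3 hepta-2,6-diyn-1-ol, via lithium hexa-1,5-diyn-1-ide 2 (not isolated)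
Conditions: 1 (3 equiv), n-BuLi (1 equiv), THF, −78 °C; (CH2O)n, −78 °C to rt
Reagents that add atoms: formaldehyde (as paraformaldehyde), C=O
Why: Mono-lithiation of the diyne used in excess and addition of the acetylide to formaldehyde (alkynylation of an aldehyde) should give the propargylic alcohol, unreacted volatile 1 being removed on concentration.

Step 2
Reactants: 3 hepta-2,6-diyn-1-ol
Product: 4 triethyl(hepta-2,6-diyn-1-yloxy)silane
Conditions: Et3SiCl, imidazole, CH2Cl2, 0 °C
Reagents that add atoms: chlorotriethylsilane, CC[Si](Cl)(CC)CC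
Why: Silyl ether formation masks the propargylic oxygen as a group that HF·pyridine later removes while a tert-butyldiphenylsilyl ether stays.

Step 3
Reactants: 4 triethyl(hepta-2,6-diyn-1-yloxy)silane
Product: 7 (E)-3-methyl-8-(triethylsilyloxy)oct-2-en-6-yn-1-ol, via alkenyl(dimethyl)alane 5 (not isolated), via lithium alkenylalanate 6 (not isolated)
Conditions: Me3Al, Cp2ZrCl2 (20 mol %), CH2Cl2, 0 °C to rt; n-BuLi, THF, −78 °C; (CH2O)n, −78 °C to rt; aq. Rochelle salt
Reagents that add atoms: trimethylaluminium, C[Al](C)C; formaldehyde (as paraformaldehyde), C=O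
Why: Negishi zirconium-catalysed carboalumination adds methyl and aluminium syn across the terminal alkyne only (methyl to the internal carbon), and hydroxymethylation of the alanate with retention should give the E-allylic alcohol.

Step 4
Reactants: 7 (E)-3-methyl-8-(triethylsilyloxy)oct-2-en-6-yn-1-ol
Product: 8 [(2S,3S)-3-methyl-3-[5-(triethylsilyloxy)pent-3-yn-1-yl]oxiran-2-yl]methanol
Conditions: Ti(OiPr)4 (10 mol %), L-(+)-diethyl tartrate (12 mol %), t-BuOOH, 4 Å MS, CH2Cl2, −20 °C
Reagents that add atoms: tert-butyl hydroperoxide, CC(C)(C)OO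
Why: Sharpless asymmetric epoxidation with L-(+)-diethyl tartrate should deliver oxygen to the face that gives the (2S,3S)-epoxide, which fixes the future C6 (S) as the one stereocenter from which all others follow.

Step 5
Reactants: 8 (2S,3S)-epoxy alcohol
Product: 9 (2R,3S)-2-(chloromethyl)-3-methyl-3-[5-(triethylsilyloxy)pent-3-yn-1-yl]oxirane
Conditions: PPh3, CCl4, NaHCO3, reflux
Reagents that add atoms: tetrachloromethane, ClC(Cl)(Cl)Cl
Why: Appel reaction under neutral, buffered conditions replaces the primary hydroxyl by chloride without opening the epoxide or cleaving the silyl ether.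

Step 6
Reactants: 9 (2R,3S)-epoxy chloride, 10 (3-bromopropoxy)(tert-butyl)diphenylsilane
Product: 12 (6S)-1-(tert-butyldiphenylsilyloxy)-6-methyl-11-(triethylsilyloxy)undeca-4,9-diyn-6-ol, via dilithium alkynide alkoxide 11 (not isolated)
Conditions: LiN(iPr)2 (3.3 equiv), THF, −78 to −30 °C; 10, DMPU, −30 °C to rt
Reagents that add atoms: none
Why: Base-induced eliminative opening of the 2,3-epoxy chloride and loss of HCl (double elimination) unmask the tertiary propargylic alkoxide as its lithium acetylide without touching the C–O bond of the stereocenter, and SN2 alkylation of the acetylide with 10 installs the future C10 side chain.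

Step 7
Reactants: 12 (6S)-diynol
Product: 13 (4Z,6S)-1-(tert-butyldiphenylsilyloxy)-6-methyl-5-(tributylstannyl)-11-(triethylsilyloxy)undec-4-en-9-yn-6-ol
Conditions: Bu3SnH (slow addition), [Cp*RuCl]4 (2.5 mol %), CH2Cl2, rt
Reagents that add atoms: tributylstannane, CCCC[SnH](CCCC)CCCC
Why: Hydroxyl-directed ruthenium-catalysed trans-hydrostannation should put tin on the alkyne carbon next to the free tertiary alcohol and hydrogen trans to it (Z-alkenylstannane), the remote alkyne having no free hydroxyl to direct the catalyst.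

Step 8
Reactants: 13 (4Z,6S)-alkenylstannane, 14 cyclobutanone
Product: 16 (4Z,6S)-1-(tert-butyldiphenylsilyloxy)-5-(1-hydroxycyclobutyl)-6-methyl-11-(triethylsilyloxy)undec-4-en-9-yn-6-ol, via lithioalkene lithium alkoxide 15 (not isolated)
Conditions: MeLi (2.2 equiv), THF, −78 to 0 °C; LaCl3·2LiCl (30 mol %), 14, −78 °C
Reagents that add atoms: none
Why: Tin–lithium exchange with retention of alkene geometry and 1,2-addition of the alkenyllithium to cyclobutanone should give the 1-alkenylcyclobutanol with the side chain cis to the new carbinol carbon.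

Step 9
Reactants: 16 (4Z,6S)-diol
Product: 17 (8S,9Z)-9-[4-(tert-butyldiphenylsilyloxy)butylidene]-8-methyl-6,6-di(propan-2-yl)-8-[5-(triethylsilyloxy)pent-3-yn-1-yl]-5,7-dioxa-6-silaspiro[3.5]nonane
Conditions: iPr2Si(OTf)2, 2,6-lutidine, CH2Cl2, 0 °C to rt
Reagents that add atoms: di(propan-2-yl)silanediyl bis(trifluoromethanesulfonate), CC(C)[Si](OS(=O)(=O)C(F)(F)F)(OS(=O)(=O)C(F)(F)F)C(C)C
Why: Silylene acetal formation from the 1,3-diol and a silyl bis-triflate protects both tertiary alcohols and ties the two oxygens into a six-membered ring that later fixes the conformation about the future C5–C6 bond.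

Step 10
Reactants: 17 silylene-bridged enyne
Product: 19 (9E)-10-[3-(tert-butyldiphenylsilyloxy)propyl]-6-hydroxy-9-(2-hydroxy-1-iodoethylidene)-6-methylspiro[4.5]decan-1-one (C5, C6, C10 as in 40), via N-silylsuccinimide spiroketone 18 (not isolated)
Conditions: Ph3PAuNTf2 (5 mol %), NIS (1.2 equiv), 4 Å MS, CH2Cl2, −20 °C to rt, dark; then HF·pyridine, pyridine, THF, 0 °C
Reagents that add atoms: N-iodosuccinimide, O=C1CCC(=O)N1I
Why: Proposed new method: cationic monovalent gold activates the alkyne, alkene carbon C10 attacks alkyne carbon C9, and the positive charge building at C5 is quenched in concert by a 1,2-shift of the cyclobutane CH2 (C4) from C1 to C5, which makes the C4–C5 bond and leaves C1 as a silyloxocarbenium ion, after which NIS iodinates the alkenylgold with retention and succinimide takes over the silicon, freeing the catalyst and the ketone. The closest known reaction types are gold-catalysed enyne carbocyclizations that end in a pinacol-type shift of a siloxy-bearing carbon, including capture of the alkenylgold by NIS, and halonium- or acid-triggered ring-expanding semipinacol shifts of 1-alkenylcyclobutanols, whose combination in this mode on a silylene-bridged diol has not been described. The cyclohexane closes 6-exo-dig at the alkyne (with both alkene carbons in the new ring) and the cyclopentanone closes by enlargement of the cyclobutane through the shift that forms C4–C5. Both additions are anti and stereospecific, so iodine ends trans and CH2O cis to C10 on the new alkene, and the chain on C10 ends cis to C1 because C9 and C4 add to opposite faces of the Z-alkene, while the face itself is chosen by C6: the dioxasilinane keeps the C6–O bond beside C1, the butynyl arm is then pseudoaxial and reaches one face only, which sets C5 and C10 as in 40 with O6 cis to C1. The step needs gold to engage the alkyne before NIS attacks the alkene, exo closure, and migration of the ring CH2 in preference to the C6 methyl group; these are served by the carbophilic catalyst and the hindered alkene flanked by two siloxy carbons, by the tether length with the electron-poor propargylic carbon, and by release of cyclobutane strain. HF·pyridine then cleaves the Si–N and Si–O bonds of the spent bridge and the triethylsilyl ether while the tert-butyldiphenylsilyl ether stays.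

Step 11
Reactants: 19 iodoalkylidene spiroketone
Product: 20 (9Z)-10-[3-(tert-butyldiphenylsilyloxy)propyl]-6-hydroxy-9-(1-hydroxypropan-2-ylidene)-6-methylspiro[4.5]decan-1-one
Conditions: SnMe4, Pd2(dba)3 (5 mol %), AsPh3, CuI (10 mol %), NMP, 60 °C
Reagents that add atoms: tetramethylstannane, C[Sn](C)(C)C
Why: Stille coupling (copper-assisted methyl transfer from SnMe4) should replace iodine by methyl with retention, giving the tetrasubstituted alkene with CH2OH cis to C10.

Step 12
Reactants: 20 spiroketone diol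
Product: 23 (9Z)-10-[3-(tert-butyldiphenylsilyloxy)propyl]-9-(1-hydroxypropan-2-ylidene)-6-methyl-6-(trimethylsilyloxy)spiro[4.5]dec-2-en-1-one, via tris(trimethylsilyl) enol ether 21 (not isolated), via bis(trimethylsilyl) enone 22 (not isolated)
Conditions: Me3SiOTf, Et3N, CH2Cl2, 0 °C; Pd(OAc)2 (1.1 equiv), MeCN, rt; citric acid (cat.), MeOH, 0 °C
Reagents that add atoms: trimethylsilyl trifluoromethanesulfonate, C[Si](C)(C)OS(=O)(=O)C(F)(F)F
Why: Soft enolization with the silyl triflate (only C2 can enolize because C5 is quaternary, and both hydroxyls are capped at once, which prevents retro-aldol opening) and Saegusa–Ito oxidation should give the cyclopentenone, and mild acid methanolysis frees only the primary allylic alcohol.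

Step 13
Reactants: 23 cyclopentenone
Product: 24 (1S-configured as in 40) 10-[3-(tert-butyldiphenylsilyloxy)propyl]-9-[(Z)-1-hydroxypropan-2-ylidene]-6-methyl-6-(trimethylsilyloxy)spiro[4.5]dec-2-en-1-ol
Conditions: NaBH4, CeCl3·7H2O, MeOH, −78 °C
Reagents that add atoms: none
Why: Luche 1,2-reduction, in which hydride is expected to approach C1 from the side of C10 and away from the fully substituted, silyloxy-bearing C6, should set the C1 hydroxyl cis to C6.

Step 14
Reactants: 24 allylic diol
Product: 25 (2Z)-2-[10-[3-(tert-butyldiphenylsilyloxy)propyl]-1-hydroxy-6-methyl-6-(trimethylsilyloxy)spiro[4.5]dec-2-en-9-ylidene]propanal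
Conditions: TEMPO (10 mol %), PhI(OAc)2, CH2Cl2, rt
Reagents that add atoms: none
Why: TEMPO/PhI(OAc)2 oxidation is selective for the primary allylic alcohol over the hindered secondary one and should give the tetrasubstituted enal without change of alkene geometry.

Step 15
Reactants: 26 chloro(dimethyl)vinylsilane
Product: 28 1-(1-bromoethenyl)-N,N-diethyl-1,1-dimethylsilanamine, via dibromide 27 (not isolated)
Conditions: Br2, CH2Cl2, −78 °C; Et2NH (3.2 equiv), Et2O, reflux; distillation
Reagents that add atoms: bromine, BrBr; diethylamine, CCNCC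
Why: Bromine addition to the vinylsilane and amine-induced dehydrobromination with loss of the proton alpha to silicon, together with aminolysis of the Si–Cl bond, should give the 1-bromovinyl aminosilane (halogenation–elimination).

Step 16
Reactants: 25 hydroxy enal, 28 1-bromovinyl aminosilane
Product: 29 (1-bromoethenyl)dimethylsilyl ether of 25 at O1
Conditions: 28 (1.5 equiv), imidazole (20 mol %), CH2Cl2, rt
Reagents that add atoms: none
Why: Silylation of the secondary alcohol by Si–N/Si–O exchange, driven by loss of diethylamine, attaches the radical precursor to O1.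

Step 17
Reactants: 29 bromovinylsilyl ether
Product: 30 oxasilolane enal: C1–O–Si(CH3)2–C(=CH2)–C2 ring cis-fused to the cyclopentane, C2–C3 saturated
Conditions: Bu3SnH (syringe pump), AIBN (10 mol %), benzene, 80 °C
Reagents that add atoms: none
Why: Silicon-tethered 5-exo-trig cyclization of the alkenyl radical onto C2 can take place only on the face of O1, which gives the cis-fused oxasilolane (new C2 stereocenter cis to O1), and the C3 radical is reduced by the tin hydride.

Step 18
Reactants: 31 prop-2-yn-1-ol, 32 5-bromo-2-methylpent-2-ene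
Product: 35 (2Z)-3-iodo-2-(4-methylpent-3-en-1-yl)prop-2-en-1-ol, via Grignard reagent 33 (not isolated), via alkenylmagnesium bromide 34 (not isolated)
Conditions: 32, Mg, THF; 31 (0.4 equiv), CuI (10 mol %), Et2O, 0 °C to rt; I2, −40 to 0 °C
Reagents that add atoms: iodine, II
Why: Copper-catalysed anti carbomagnesiation of the magnesium alkoxide of propargyl alcohol (magnesium chelated by oxygen) and iodinolysis with retention should give the Z-iodoalkene with iodine cis to CH2OH.

Step 19
Reactants: 35 Z-iodoalkene, 36 (E)-1,2-bis(tributylstannyl)ethene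
Product: 37 (2Z,4E)-2-(4-methylpent-3-en-1-yl)-5-(tributylstannyl)penta-2,4-dien-1-ol
Conditions: 36 (2 equiv), PdCl2(MeCN)2 (5 mol %), DMF, rt
Reagents that add atoms: none
Why: Stille coupling of the alkenyl iodide with one tin of the bis-stannane used in excess, with retention at both alkenes, should give the (2Z,4E)-dienylstannane.

Step 20
Reactants: 37 dienylstannane
Product: 38 (2Z,4E)-5-iodo-2-(4-methylpent-3-en-1-yl)penta-2,4-dien-1-ol
Conditions: I2, CH2Cl2, 0 °C, dark
Reagents that add atoms: iodine, II
Why: Iododestannylation replaces tin by iodine with retention of configuration.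

Step 21
Reactants: 30 oxasilolane enal, 38 dienyl iodide
Product: 40 target CNP0249558.2, via silylated triene 39 (not isolated)
Conditions: Pd(dba)2 (5 mol %), Bu4NF (6 equiv), THF, rt
Reagents that add atoms: none
Why: Hiyama–Denmark coupling, in which fluoride opens the oxasilolane to a pentacoordinate siliconate that transmetalates to the dienylpalladium iodide with retention at all alkenes and frees O1, should give the triene, and the excess fluoride then removes the trimethylsilyl and tert-butyldiphenylsilyl groups.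

**Compound list**

1 | hexa-1,5-diyne | C#CCCC#C | starting material
2 | lithium hexa-1,5-diyn-1-ide | [Li]C#CCCC#C | intermediate (not isolated)
3 | hepta-2,6-diyn-1-ol | OCC#CCCC#C | intermediate
4 | triethyl(hepta-2,6-diyn-1-yloxy)silane | CC[Si](CC)(CC)OCC#CCCC#C | intermediate
5 | dimethyl[(1E)-2-methyl-7-(triethylsilyloxy)hept-1-en-5-yn-1-yl]alane | C[Al](C)/C=C(\C)CCC#CCO[Si](CC)(CC)CC | intermediate (not isolated)
6 | lithium butyl(dimethyl)[(1E)-2-methyl-7-(triethylsilyloxy)hept-1-en-5-yn-1-yl]alanate | [Li+].CCCC[Al-](C)(C)/C=C(\C)CCC#CCO[Si](CC)(CC)CC | intermediate (not isolated)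
7 | (E)-3-methyl-8-(triethylsilyloxy)oct-2-en-6-yn-1-ol | OC/C=C(\C)CCC#CCO[Si](CC)(CC)CC | intermediate
8 | [(2S,3S)-3-methyl-3-[5-(triethylsilyloxy)pent-3-yn-1-yl]oxiran-2-yl]methanol | OC[C@@H]1O[C@@]1(C)CCC#CCO[Si](CC)(CC)CC | intermediate
9 | (2R,3S)-2-(chloromethyl)-3-methyl-3-[5-(triethylsilyloxy)pent-3-yn-1-yl]oxirane | ClC[C@@H]1O[C@@]1(C)CCC#CCO[Si](CC)(CC)CC | intermediate
10 | (3-bromopropoxy)(tert-butyl)diphenylsilane | BrCCCO[Si](c1ccccc1)(c1ccccc1)C(C)(C)C | starting material
11 | dilithium salt (C1 acetylide, O3 alkoxide) of (3S)-3-methyl-8-(triethylsilyloxy)octa-1,6-diyn-3-ol | [Li]C#C[C@@](C)(O[Li])CCC#CCO[Si](CC)(CC)CC | intermediate (not isolated)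
12 | (6S)-1-(tert-butyldiphenylsilyloxy)-6-methyl-11-(triethylsilyloxy)undeca-4,9-diyn-6-ol | CC(C)(C)[Si](c1ccccc1)(c1ccccc1)OCCCC#C[C@@](C)(O)CCC#CCO[Si](CC)(CC)CC | intermediate
13 | (4Z,6S)-1-(tert-butyldiphenylsilyloxy)-6-methyl-5-(tributylstannyl)-11-(triethylsilyloxy)undec-4-en-9-yn-6-ol | CC(C)(C)[Si](c1ccccc1)(c1ccccc1)OCCC/C=C(\[Sn](CCCC)(CCCC)CCCC)[C@@](C)(O)CCC#CCO[Si](CC)(CC)CC | intermediate
14 | cyclobutanone | O=C1CCC1 | starting material
15 | 5-lithio lithium alkoxide derived from 13 (tin replaced by lithium, geometry retained) | CC(C)(C)[Si](c1ccccc1)(c1ccccc1)OCCC/C=C(\[Li])[C@@](C)(O[Li])CCC#CCO[Si](CC)(CC)CC | intermediate (not isolated)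
16 | (4Z,6S)-1-(tert-butyldiphenylsilyloxy)-5-(1-hydroxycyclobutyl)-6-methyl-11-(triethylsilyloxy)undec-4-en-9-yn-6-ol | CC(C)(C)[Si](c1ccccc1)(c1ccccc1)OCCC/C=C(\C1(O)CCC1)[C@@](C)(O)CCC#CCO[Si](CC)(CC)CC | intermediate
17 | (8S,9Z)-9-[4-(tert-butyldiphenylsilyloxy)butylidene]-8-methyl-6,6-di(propan-2-yl)-8-[5-(triethylsilyloxy)pent-3-yn-1-yl]-5,7-dioxa-6-silaspiro[3.5]nonane | CC(C)(C)[Si](c1ccccc1)(c1ccccc1)OCCC/C=C1\C2(CCC2)O[Si](C(C)C)(C(C)C)O[C@@]1(C)CCC#CCO[Si](CC)(CC)CC | intermediate
18 | (9E)-10-[3-(tert-butyldiphenylsilyloxy)propyl]-6-{[di(propan-2-yl)(2,5-dioxopyrrolidin-1-yl)silyl]oxy}-9-[1-iodo-2-(triethylsilyloxy)ethylidene]-6-methylspiro[4.5]decan-1-one (C5, C6, C10 as in 40) | C1CC[C@]2([C@H](CCCO[Si](c3ccccc3)(c3ccccc3)C(C)(C)C)/C(=C(/I)CO[Si](CC)(CC)CC)CC[C@]2(C)O[Si](C(C)C)(C(C)C)N3C(=O)CCC3=O)C1=O | intermediate (not isolated)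
19 | (9E)-10-[3-(tert-butyldiphenylsilyloxy)propyl]-6-hydroxy-9-(2-hydroxy-1-iodoethylidene)-6-methylspiro[4.5]decan-1-one (C5, C6, C10 as in 40) | C1CC[C@]2([C@H](CCCO[Si](c3ccccc3)(c3ccccc3)C(C)(C)C)/C(=C(/I)CO)CC[C@]2(C)O)C1=O | intermediate
20 | (9Z)-10-[3-(tert-butyldiphenylsilyloxy)propyl]-6-hydroxy-9-(1-hydroxypropan-2-ylidene)-6-methylspiro[4.5]decan-1-one | C1CC[C@]2([C@H](CCCO[Si](c3ccccc3)(c3ccccc3)C(C)(C)C)/C(=C(/C)CO)CC[C@]2(C)O)C1=O | intermediate
21 | tris(trimethylsilyl) derivative of 20 (C1 silyl enol ether toward C2, O6 and primary O silylated) | C1C[C@]2([C@H](CCCO[Si](c3ccccc3)(c3ccccc3)C(C)(C)C)/C(=C(/C)CO[Si](C)(C)C)CC[C@]2(C)O[Si](C)(C)C)C(O[Si](C)(C)C)=C1 | intermediate (not isolated)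
22 | spiro[4.5]dec-2-en-1-one with O6 and the primary allylic oxygen as trimethylsilyl ethers | C1[C@]2([C@H](CCCO[Si](c3ccccc3)(c3ccccc3)C(C)(C)C)/C(=C(/C)CO[Si](C)(C)C)CC[C@]2(C)O[Si](C)(C)C)C(=O)C=C1 | intermediate (not isolated)
23 | (9Z)-10-[3-(tert-butyldiphenylsilyloxy)propyl]-9-(1-hydroxypropan-2-ylidene)-6-methyl-6-(trimethylsilyloxy)spiro[4.5]dec-2-en-1-one | C1[C@]2([C@H](CCCO[Si](c3ccccc3)(c3ccccc3)C(C)(C)C)/C(=C(/C)CO)CC[C@]2(C)O[Si](C)(C)C)C(=O)C=C1 | intermediate
24 | corresponding spiro[4.5]dec-2-en-1-ol, C1 hydroxyl cis to C6 (C1 as in 40) | C1[C@]2([C@H](CCCO[Si](c3ccccc3)(c3ccccc3)C(C)(C)C)/C(=C(/C)CO)CC[C@]2(C)O[Si](C)(C)C)[C@@H](O)C=C1 | intermediate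
25 | (2Z)-2-[10-[3-(tert-butyldiphenylsilyloxy)propyl]-1-hydroxy-6-methyl-6-(trimethylsilyloxy)spiro[4.5]dec-2-en-9-ylidene]propanal | C1[C@]2([C@H](CCCO[Si](c3ccccc3)(c3ccccc3)C(C)(C)C)/C(=C(/C)C=O)CC[C@]2(C)O[Si](C)(C)C)[C@@H](O)C=C1 | intermediate
26 | chloro(dimethyl)vinylsilane | C=C[Si](C)(C)Cl | starting material
27 | chloro(1,2-dibromoethyl)dimethylsilane (racemic) | BrCC(Br)[Si](C)(C)Cl | intermediate (not isolated)
28 | 1-(1-bromoethenyl)-N,N-diethyl-1,1-dimethylsilanamine | C=C(Br)[Si](C)(C)N(CC)CC | intermediate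
29 | (1-bromoethenyl)dimethylsilyl ether of 25 at O1 | C1[C@]2([C@H](CCCO[Si](c3ccccc3)(c3ccccc3)C(C)(C)C)/C(=C(/C)C=O)CC[C@]2(C)O[Si](C)(C)C)[C@@H](O[Si](C)(C)C(Br)=C)C=C1 | intermediate
30 | oxasilolane enal: C1–O–Si(CH3)2–C(=CH2)–C2 ring cis-fused to the cyclopentane, (Z)-enal at C9, O6 trimethylsilyl, chain tert-butyldiphenylsilyl ether (C1, C2, C5, C6, C10 as in 40) | C=C3[C@H]1CC[C@]2([C@H](CCCO[Si](c4ccccc4)(c4ccccc4)C(C)(C)C)/C(=C(/C)C=O)CC[C@]2(C)O[Si](C)(C)C)[C@H]1O[Si]3(C)C | intermediate
31 | prop-2-yn-1-ol | C#CCO | starting material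
32 | 5-bromo-2-methylpent-2-ene | CC(C)=CCCBr | starting material
33 | (4-methylpent-3-en-1-yl)magnesium bromide | CC(C)=CCC[Mg]Br | intermediate (not isolated)
34 | bromomagnesium (2Z)-3-(bromomagnesio)-2-(4-methylpent-3-en-1-yl)prop-2-en-1-olate | Br[Mg]/C=C(\CO[Mg]Br)CCC=C(C)C | intermediate (not isolated)
35 | (2Z)-3-iodo-2-(4-methylpent-3-en-1-yl)prop-2-en-1-ol | I/C=C(\CO)CCC=C(C)C | intermediate
36 | (E)-1,2-bis(tributylstannyl)ethene | CCCC[Sn](CCCC)(CCCC)/C=C/[Sn](CCCC)(CCCC)CCCC | starting material
37 | (2Z,4E)-2-(4-methylpent-3-en-1-yl)-5-(tributylstannyl)penta-2,4-dien-1-ol | CCCC[Sn](CCCC)(CCCC)/C=C/C=C(\CO)CCC=C(C)C | intermediate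
38 | (2Z,4E)-5-iodo-2-(4-methylpent-3-en-1-yl)penta-2,4-dien-1-ol | I/C=C/C=C(\CO)CCC=C(C)C | intermediate
39 | 40 carrying O6 trimethylsilyl and the tert-butyldiphenylsilyl ether on the propyl chain | C=C(/C=C/C=C(\CO)CCC=C(C)C)[C@H]1CC[C@]2([C@H](CCCO[Si](c3ccccc3)(c3ccccc3)C(C)(C)C)/C(=C(/C)C=O)CC[C@]2(C)O[Si](C)(C)C)[C@H]1O | intermediate (not isolated)
40 | (2Z)-2-[(1S,2R,5S,6S,10R)-1,6-dihydroxy-10-(3-hydroxypropyl)-2-[(3E,5Z)-6-(hydroxymethyl)-10-methylundeca-1,3,5,9-tetraen-2-yl]-6-methylspiro[4.5]decan-9-ylidene]propanal (numbering of the overview), CNP0249558.2 | C=C(/C=C/C=C(\CO)CCC=C(C)C)[C@H]1CC[C@]2([C@H](CCCO)/C(=C(/C)C=O)CC[C@]2(C)O)[C@H]1O | target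

**Step count and risks**

Total step count: 21. Longest linear sequence: 17 steps (steps 1 to 14, 16, 17 and 21).

Steps most likely to fail:

Step 10. NIS may attack the alkene before the gold-bound alkyne is engaged, the alkenylgold may be protonated instead of iodinated, or a siloxy oxygen may add to the activated alkyne; any of these diverts material from the cascade. The fallback uses known reactions in two stages and sets out from 17. NIS alone in MeCN at 0 °C triggers the halonium-induced ring-expanding semipinacol shift of the alkenylcyclobutanol silyl ether and should give the alpha-quaternary cyclopentanone iodide F1, in which C4–C5 is already formed. An iodine atom-transfer 6-exo-dig radical cyclization ((Bu3Sn)2 (10 mol %), hν, benzene) then closes the cyclohexane onto the alkyne and returns to the route at 18, which the HF·pyridine treatment of step 10 converts into 19. Control of C5, C10 and the alkene geometry is weaker in this sequence, so isomers would have to be separated at 19.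

Step 17. Stannyl radicals may add to or reduce the conjugated aldehyde, and the alkenyl radical may be quenched by hydrogen transfer before it closes. The fallback removes the aldehyde from the radical step and sets out from 24. Primary-selective acetylation (AcCl, 2,4,6-collidine, CH2Cl2, −78 °C) should give the monoacetate F2, silylation with 28 the bromovinylsilyl ether F3, and the same tin hydride cyclization the acetoxy oxasilolane F4. Reductive removal of the acetate (i-Bu2AlH, CH2Cl2, −78 °C) should give the allylic alcohol F5, and MnO2 oxidation returns to the route at 30.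

Step 21. The hindered alkenylsiliconate may lose silicon by protonation, and the enal and the triene may degrade in basic fluoride while transmetalation is slow. The fallback exchanges silicon for bromine first and sets out from 30. Bromine (CH2Cl2, −78 °C) adds across the vinylsilane to give the dibromide F6. Bu4NF then induces beta-elimination of silicon and the primary bromide (bromodesilylation) and removes all silyl groups, which should give the 2-bromoalkene triol F7. Stille coupling of F7 with stannane 37 (Pd2(dba)3, AsPh3, CuI, DMF, rt) returns to the route at 40.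

Further compounds
F1 | step 10 | 2-[4-(tert-butyldiphenylsilyloxy)-1-iodobutyl]-2-[(2S)-2-{[di(propan-2-yl)(2,5-dioxopyrrolidin-1-yl)silyl]oxy}-7-(triethylsilyloxy)hept-5-yn-2-yl]cyclopentan-1-one (quaternary carbon as C5 of 40, iodide from anti addition) | C1CC[C@]([C@@](C)(O[Si](C(C)C)(C(C)C)N2C(=O)CCC2=O)CCC#CCO[Si](CC)(CC)CC)([C@@H](I)CCCO[Si](c2ccccc2)(c2ccccc2)C(C)(C)C)C1=O
F2 | step 17 | primary allylic acetate of 24 | C1[C@]2([C@H](CCCO[Si](c3ccccc3)(c3ccccc3)C(C)(C)C)/C(=C(/C)COC(C)=O)CC[C@]2(C)O[Si](C)(C)C)[C@@H](O)C=C1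
F3 | step 17 | (1-bromoethenyl)dimethylsilyl ether of F2 at O1 | C1[C@]2([C@H](CCCO[Si](c3ccccc3)(c3ccccc3)C(C)(C)C)/C(=C(/C)COC(C)=O)CC[C@]2(C)O[Si](C)(C)C)[C@@H](O[Si](C)(C)C(Br)=C)C=C1
F4 | step 17 | oxasilolane as 30 with CH2OAc in place of CHO | C=C3[C@H]1CC[C@]2([C@H](CCCO[Si](c4ccccc4)(c4ccccc4)C(C)(C)C)/C(=C(/C)COC(C)=O)CC[C@]2(C)O[Si](C)(C)C)[C@H]1O[Si]3(C)C
F5 | step 17 | oxasilolane as 30 with CH2OH in place of CHO | C=C3[C@H]1CC[C@]2([C@H](CCCO[Si](c4ccccc4)(c4ccccc4)C(C)(C)C)/C(=C(/C)CO)CC[C@]2(C)O[Si](C)(C)C)[C@H]1O[Si]3(C)C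
F6 | step 21 | dibromide of 30 (Br2 added across the exocyclic methylidene, mixture at the brominated ring carbon) | BrCC3(Br)[C@H]1CC[C@]2([C@H](CCCO[Si](c4ccccc4)(c4ccccc4)C(C)(C)C)/C(=C(/C)C=O)CC[C@]2(C)O[Si](C)(C)C)[C@H]1O[Si]3(C)C
F7 | step 21 | (2Z)-2-[2-(1-bromoethenyl)-1,6-dihydroxy-10-(3-hydroxypropyl)-6-methylspiro[4.5]decan-9-ylidene]propanal (stereocenters as in 40) | C=C(Br)[C@H]1CC[C@]2([C@H](CCCO)/C(=C(/C)C=O)CC[C@]2(C)O)[C@H]1O
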